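The route builds the fused dihydrofuran (ring oxygen O1 on the stereogenic C2–H, free hydroxyl on the exocyclic CMe2 carbon) from the isomeric pyran, in which O1 sits on CMe2 and the hydroxyl on the CH carbon. Activating the secondary C3 alcohol of a (3R)-2,2-dimethylchroman-3-ol lets O1 shift to C3 with inversion while water takes the CMe2 carbon. One operation thus gives the five-membered ring, the tertiary carbinol and the (S) centre. The precursor is the bis-MOM-protected 8-isobutyryl chromanol, whose stereocentre comes from a manganese-salen chromene epoxidation. Deprotection and gem-diprenylation of the last free ring carbon finish the target.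

Key step: step 6

Assumption: the target is a β-triketone drawn in one enol form, and the last step is taken to deliver it as that equilibrating tautomer. Chroman locants (O1, C2, C3, C4, C4a … C8a) are used for 7–11 and benzofuran locants (O1, C2, C3, C3a … C7a) from 12 on.

Step 1
Reactants: 1 phloroglucinol; 2 isobutyryl chloride
Product: 3 2-methyl-1-(2,4,6-trihydroxyphenyl)propan-1-one
Conditions: AlCl3 (4 equiv), CH2Cl2/MeNO2, 0 °C to rt; ice/aq. HCl work-up
Reagents that add atoms: none
Why: Friedel–Crafts C-acylation of the electron-rich arene stops after one acyl group because the aluminium-chelated aryl ketone deactivates the ring, and any aryl ester formed first is carried on to the ketone by Fries rearrangement in the same medium.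

Step 2
Reactants: 3 2-methyl-1-(2,4,6-trihydroxyphenyl)propan-1-one
Product: 4 1-[2-hydroxy-4,6-bis(methoxymethoxy)phenyl]-2-methylpropan-1-one
Conditions: MOMCl (2.2 equiv), iPr2NEt (3 equiv), CH2Cl2, 0 °C to rt
Reagents that add atoms: chloromethyl methyl ether, COCCl
Why: Williamson-type O-alkylation (MOM ether formation) takes two hydroxyls, whereas the one that remains hydrogen-bonded to the ketone is the least reactive towards base and electrophile and stays free at this stoichiometry.

Step 3
Reactants: 4 1-[2-hydroxy-4,6-bis(methoxymethoxy)phenyl]-2-methylpropan-1-one; 5 3-methylbut-2-enal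
Product: 7 1-[5,7-bis(methoxymethoxy)-2,2-dimethyl-2H-chromen-8-yl]-2-methylpropan-1-one, via ortho-quinone methide 6 (not isolated)
Conditions: 3-methylbut-2-enal (3 equiv), pyridine, 140 °C, sealed tube
Reagents that add atoms: none
Why: Base-mediated phenol–enal condensation (Knoevenagel-type attack of the ortho carbon on the aldehyde, then loss of water) gives ortho-quinone methide 6, which closes by oxa-6π electrocyclisation; only one hydroxyl is free and its only unsubstituted ortho carbon is C3, so a single chromene regioisomer can arise.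

Step 4
Reactants: 7 1-[5,7-bis(methoxymethoxy)-2,2-dimethyl-2H-chromen-8-yl]-2-methylpropan-1-one
Product: 8 1-[(3R,4R)-3,4-epoxy-5,7-bis(methoxymethoxy)-2,2-dimethylchroman-8-yl]-2-methylpropan-1-one
Conditions: (R,R)-[N,N'-bis(3,5-di-tert-butylsalicylidene)cyclohexane-1,2-diaminato]MnCl (4 mol %), 4-phenylpyridine N-oxide (20 mol %), aq. NaOCl buffered to pH 11.3, CH2Cl2, 0 °C; crude epoxide taken on directly
Reagents that add atoms: sodium hypochlorite, [Na+].[O-]Cl
Why: Jacobsen–Katsuki epoxidation, for which cis-olefins of the 2,2-dimethylchromene class are the best substrates; the (R,R) ligand directs oxo transfer to the face that gives the (3R,4R) epoxide (catalyst control), and the cold basic medium spares the acid-sensitive epoxide and the MOM ethers.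

Step 5
Reactants: 8 1-[(3R,4R)-3,4-epoxy-5,7-bis(methoxymethoxy)-2,2-dimethylchroman-8-yl]-2-methylpropan-1-one
Product: 9 (R)-1-[3-hydroxy-5,7-bis(methoxymethoxy)-2,2-dimethylchroman-8-yl]-2-methylpropan-1-one
Conditions: H2 (1 atm), 10% Pd/C, EtOAc, rt
Reagents that add atoms: none
Why: Palladium-catalysed hydrogenolysis cleaves only the benzylic C4–O bond of the epoxide, so the C3–O bond and the (3R) configuration pass unchanged into the chromanol, while the hindered di-ortho-substituted aryl ketone and the MOM ethers are inert at one atmosphere.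

Step 6
Reactants: 9 (R)-1-[3-hydroxy-5,7-bis(methoxymethoxy)-2,2-dimethylchroman-8-yl]-2-methylpropan-1-one
Product: 12 (S)-1-[2-(2-hydroxypropan-2-yl)-4,6-bis(methoxymethoxy)-2,3-dihydro-1-benzofuran-7-yl]-2-methylpropan-1-one, via secondary triflate 10 (not isolated), via epoxonium triflate 11 (not isolated)
Conditions: Tf2O (1.2 equiv), 2,6-di-tert-butyl-4-methylpyridine (3 equiv), CH2Cl2, −78 °C; then THF/H2O, −40 °C to rt
Reagents that add atoms: water, O
Why: Triflation of the C3 hydroxyl gives the neopentyl-type triflate 10, which resists direct displacement; ring oxygen O1 instead expels triflate from the side opposite the leaving group to form the bicyclic epoxonium ion 11, and water then attacks its CMe2 carbon and cleaves the original O1–CMe2 bond. The closest known reaction type is the anchimerically assisted ring contraction of activated 2,2-dimethylchroman-3-ols and tetrahydropyran-3-ols to 2-(1-substituted 1-methylethyl) five-membered cyclic ethers. The new O1–C3 bond is made by 3-exo-tet closure, and the oxirane so formed becomes the dihydrofuran ring once its other C–O bond is opened. The only stereocentre, C2 of the dihydrofuran (formerly C3), is fixed by this stereospecific backside displacement, so the (3R) carbinol from the epoxidation is relayed with one inversion to (S) (substrate control). Opening at the tertiary and not the secondary epoxonium carbon is required and is secured by the gem-dimethyl carbon, which carries most of the positive charge; shift of the aryl carbon instead of O1 would leave a primary cation and should not compete. The hindered non-nucleophilic pyridine and the low temperature limit proton loss to the isopropenyl compound and keep the MOM ethers and the twisted, hindered ketone out of reach of the anhydride.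

Step 7
Reactants: 12 (S)-1-[2-(2-hydroxypropan-2-yl)-4,6-bis(methoxymethoxy)-2,3-dihydro-1-benzofuran-7-yl]-2-methylpropan-1-one
Product: 13 (S)-1-[4,6-dihydroxy-2-(2-hydroxypropan-2-yl)-2,3-dihydro-1-benzofuran-7-yl]-2-methylpropan-1-one
Conditions: HCl (2 M), MeOH, rt to 40 °C
Reagents that add atoms: none
Why: Acid-catalysed acetal methanolysis removes both aryl MOM ethers, whereas the tertiary carbinol should not ionise under these conditions because the adjacent ring C–O bond destabilises the cation, so the dihydrofuran and its stereocentre are retained.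

Step 8
Reactants: 13 (S)-1-[4,6-dihydroxy-2-(2-hydroxypropan-2-yl)-2,3-dihydro-1-benzofuran-7-yl]-2-methylpropan-1-one; 14 prenyl bromide
Product: 16 garcinielliptone HD, via 5-prenyl phenol 15 (not isolated)
Conditions: prenyl bromide (2.3 equiv in all), 10% aq. KOH, 0 °C
Reagents that add atoms: prenyl bromide (second equivalent), CC(C)=CCBr
Why: Alkylative dearomatisation of an acylphloroglucinol (the lupulone-type gem-diprenylation) consumes two molecules of prenyl bromide: in aqueous KOH the solvated phenoxides react at carbon, the first molecule at the only unsubstituted ring carbon C5 to give 15 and the second again at C5, which is ortho to both phenoxide oxygens, giving the non-stereogenic quaternary carbon and the enolised β-triketone with the C2 stereocentre untouched.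

Compound list
1 | phloroglucinol | Oc1cc(O)cc(O)c1 | starting material
2 | isobutyryl chloride | CC(C)C(Cl)=O | starting material
3 | 2-methyl-1-(2,4,6-trihydroxyphenyl)propan-1-one | CC(C)C(=O)c1c(O)cc(O)cc1O | intermediate
4 | 1-[2-hydroxy-4,6-bis(methoxymethoxy)phenyl]-2-methylpropan-1-one | CC(C)C(=O)c1c(O)cc(OCOC)cc1OCOC | intermediate
5 | 3-methylbut-2-enal | CC(C)=CC=O | starting material
6 | 2-isobutyryl-3,5-bis(methoxymethoxy)-6-[(Z)-3-methylbut-2-en-1-ylidene]cyclohexa-2,4-dien-1-one (ortho-quinone methide, not isolated) | O=C1C(C(=O)C(C)C)=C(OCOC)C=C(OCOC)/C1=C/C=C(C)C | intermediate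
7 | 1-[5,7-bis(methoxymethoxy)-2,2-dimethyl-2H-chromen-8-yl]-2-methylpropan-1-one | O1C(C)(C)C=Cc2c(OCOC)cc(OCOC)c(C(=O)C(C)C)c12 | intermediate
8 | 1-[(3R,4R)-3,4-epoxy-5,7-bis(methoxymethoxy)-2,2-dimethylchroman-8-yl]-2-methylpropan-1-one | O1C(C)(C)[C@@H]2O[C@@H]2c3c(OCOC)cc(OCOC)c(C(=O)C(C)C)c13 | intermediate
9 | (R)-1-[3-hydroxy-5,7-bis(methoxymethoxy)-2,2-dimethylchroman-8-yl]-2-methylpropan-1-one | O1C(C)(C)[C@H](O)Cc2c(OCOC)cc(OCOC)c(C(=O)C(C)C)c12 | intermediate
10 | (R)-8-isobutyryl-5,7-bis(methoxymethoxy)-2,2-dimethylchroman-3-yl trifluoromethanesulfonate (not isolated) | O1C(C)(C)[C@H](OS(=O)(=O)C(F)(F)F)Cc2c(OCOC)cc(OCOC)c(C(=O)C(C)C)c12 | intermediate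
11 | bicyclic epoxonium (oxiranium) triflate in which O1 bridges CMe2 and the inverted C3 (not isolated) | CC1(C)[C@@H]2Cc3c(OCOC)cc(OCOC)c(C(=O)C(C)C)c3[O+]12.[O-]S(=O)(=O)C(F)(F)F | intermediate
12 | (S)-1-[2-(2-hydroxypropan-2-yl)-4,6-bis(methoxymethoxy)-2,3-dihydro-1-benzofuran-7-yl]-2-methylpropan-1-one | O1[C@H](C(C)(C)O)Cc2c(OCOC)cc(OCOC)c(C(=O)C(C)C)c12 | intermediate
13 | (S)-1-[4,6-dihydroxy-2-(2-hydroxypropan-2-yl)-2,3-dihydro-1-benzofuran-7-yl]-2-methylpropan-1-one | O1[C@H](C(C)(C)O)Cc2c(O)cc(O)c(C(=O)C(C)C)c12 | intermediate
14 | prenyl bromide (1-bromo-3-methylbut-2-ene) | CC(C)=CCBr | starting material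
15 | (S)-1-[4,6-dihydroxy-2-(2-hydroxypropan-2-yl)-5-(3-methylbut-2-en-1-yl)-2,3-dihydro-1-benzofuran-7-yl]-2-methylpropan-1-one (not isolated) | O1[C@H](C(C)(C)O)Cc2c(O)c(CC=C(C)C)c(O)c(C(=O)C(C)C)c12 | intermediate
16 | garcinielliptone HD [(2S)-7-(1-hydroxy-2-methylpropylidene)-2-(2-hydroxypropan-2-yl)-5,5-bis(3-methylbut-2-en-1-yl)-2,3-dihydro-1-benzofuran-4,6(5H,7H)-dione] | CC(C)=CCC1(CC=C(C)C)C(=O)C2=C(O[C@H](C(C)(C)O)C2)/C(=C(/O)C(C)C)C1=O | target

Total step count: 8. Longest linear sequence: 8 steps, from phloroglucinol 1 to 16.

Steps most likely to fail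

1. Step 6. Proton loss from the bridged oxonium ion may outrun its capture by water, or the excess anhydride may attack the acetal protecting groups during the aqueous stage. The fallback sets out from 9 and makes elimination the intended outcome. Tf2O and 2,6-di-tert-butyl-4-methylpyridine in dry CH2Cl2 from −78 °C to rt, with no water added, should carry 9 through 10 and 11 to (S)-1-[4,6-bis(methoxymethoxy)-2-(prop-1-en-2-yl)-2,3-dihydro-1-benzofuran-7-yl]-2-methylpropan-1-one F1. A Mukaiyama hydration (Co(acac)2, divalent cobalt, with PhSiH3 and O2 in iPrOH/THF at rt, then a reductive work-up) should add water in the Markovnikov sense to the 1,1-disubstituted alkene. The radical at the exocyclic carbon is trapped by oxygen without touching C2, and the route is rejoined at 12.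

2. Step 8. Alkylation on oxygen or at the already substituted ring-fusion carbon C3a, and stalling after the first prenyl group, may compete with double C-alkylation at C5; O-prenyl ethers do not revert in aqueous KOH. The fallback sets out from 13 and uses a Tsuji–Trost allylation with allyl methyl carbonate and Pd(PPh3)4 (zerovalent palladium) in THF at rt. Any O-allyl product is re-ionised by the catalyst, so the material is funnelled to carbon. This should pass through (S)-1-[4,6-dihydroxy-2-(2-hydroxypropan-2-yl)-5-(prop-2-en-1-yl)-2,3-dihydro-1-benzofuran-7-yl]-2-methylpropan-1-one F2, which is not isolated, to (2S)-7-(1-hydroxy-2-methylpropylidene)-2-(2-hydroxypropan-2-yl)-5,5-di(prop-2-en-1-yl)-2,3-dihydro-1-benzofuran-4,6(5H,7H)-dione F3. Double olefin cross-metathesis of F3 with excess 2-methylbut-2-ene and the second-generation Grubbs catalyst (H2IMes)(PCy3)Cl2Ru=CHPh in CH2Cl2 at 40 °C should turn both allyl groups into prenyl groups and rejoin the route at 16.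

3. Step 3. Carbon–carbon bond formation at the crowded ortho carbon of the hydrogen-bonded phenol may be slow, so that self-condensation of the enal or reversible attack through the para carbon C5 takes over. The fallback sets out from 4 and replaces the intermolecular C–C bond formation by an intramolecular one. O-Alkylation with 3-chloro-3-methylbut-1-yne (K2CO3, KI, CuI cat., acetone, reflux) should give 2-methyl-1-[2-(2-methylbut-3-yn-2-yloxy)-4,6-bis(methoxymethoxy)phenyl]propan-1-one F4. Heating F4 in xylene at 140 °C should trigger the aryl propargyl Claisen rearrangement to 1-[2-hydroxy-4,6-bis(methoxymethoxy)-3-(3-methylbuta-1,2-dien-1-yl)phenyl]-2-methylpropan-1-one F5, which is not isolated. A 1,5-hydrogen shift in F5 leads to the same quinone methide 6, whose electrocyclisation rejoins the route at 7.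

Further compounds
F1 | step 6 | (S)-1-[4,6-bis(methoxymethoxy)-2-(prop-1-en-2-yl)-2,3-dihydro-1-benzofuran-7-yl]-2-methylpropan-1-one | O1[C@H](C(C)=C)Cc2c(OCOC)cc(OCOC)c(C(=O)C(C)C)c12
F2 | step 8 | (S)-1-[4,6-dihydroxy-2-(2-hydroxypropan-2-yl)-5-(prop-2-en-1-yl)-2,3-dihydro-1-benzofuran-7-yl]-2-methylpropan-1-one | O1[C@H](C(C)(C)O)Cc2c(O)c(CC=C)c(O)c(C(=O)C(C)C)c12
F3 | step 8 | (2S)-7-(1-hydroxy-2-methylpropylidene)-2-(2-hydroxypropan-2-yl)-5,5-di(prop-2-en-1-yl)-2,3-dihydro-1-benzofuran-4,6(5H,7H)-dione | C=CCC1(CC=C)C(=O)C2=C(O[C@H](C(C)(C)O)C2)/C(=C(/O)C(C)C)C1=O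
F4 | step 3 | 2-methyl-1-[2-(2-methylbut-3-yn-2-yloxy)-4,6-bis(methoxymethoxy)phenyl]propan-1-one | CC(C)C(=O)c1c(OC(C)(C)C#C)cc(OCOC)cc1OCOC
F5 | step 3 | 1-[2-hydroxy-4,6-bis(methoxymethoxy)-3-(3-methylbuta-1,2-dien-1-yl)phenyl]-2-methylpropan-1-one | CC(C)C(=O)c1c(O)c(C=C=C(C)C)c(OCOC)cc1OCOC
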